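**Retrosynthetic overview**
1. Zyggomphic acid B ⇐ the corresponding C7 carbaldehyde (Pinnick oxidation).
2. Bicyclic aldehyde ⇐ linear (2E,4Z,6S,7E,9E,11E,13E)-hexaenal by one biomimetic intramolecular Diels–Alder reaction. The cyclohexene and cyclopentene rings form together in this single step, and the lone C6 methyl stereocentre sets the other four stereocentres.
3. Hexaenal ⇐ hexaenol (MnO2) ⇐ (Z)-vinyl iodide + propargyl alcohol/Me3Al (Negishi carboalumination/cross-coupling, builds the E-2-methyl-allylic alcohol part).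
4. (Z)-vinyl iodide ⇐ α-chiral tetraenal by Zhao iodo-olefination (sets the Z-C(Et)=CH tether alkene).
5. Tetraenal ⇐ (R)-Roche ester by three Wittig homologations with Ph3P=C(Me)CHO and a benzyl HWE.

Assumption: ring atoms use indene numbering (C1 = ethyl-bearing sp2 carbon, C3 = CHMe, C3a/C7a = ring fusion, C6/C7 = quaternary carbons); the target is (3R,3aS,6S,7R,7aR).
Assumption: the substrate-controlled Diels–Alder step favours the CHO-endo, anti-to-methyl adduct (the target's relative configuration); this is predicted from A1,3 strain, not demonstrated, and minor diastereomers would be removed by chromatography.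
Reagents that contribute atoms are numbered as compounds. Polyene intermediates (10 onward) are handled under argon, in the dark, with BHT.

**Step 1**
Reactants: 1 methyl (R)-3-hydroxy-2-methylpropanoate [(R)-Roche ester]; 2 tert-butyldimethylsilyl chloride
Product: 3 methyl (R)-3-[(tert-butyldimethylsilyl)oxy]-2-methylpropanoate
Conditions: TBSCl, imidazole, CH2Cl2, 0 °C → rt
Reagents that add atoms: TBSCl, CC(C)(C)[Si](C)(C)Cl
Why: Standard silyl ether protection of the primary alcohol; the stereocentre (future C3 of the target) is untouched.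

**Step 2**
Reactants: 3
Product: 4 (R)-3-[(tert-butyldimethylsilyl)oxy]-2-methylpropanal
Conditions: DIBAL-H (1.05 equiv), CH2Cl2, −78 °C; Rochelle salt work-up; used crude
Reagents that add atoms: none
Why: Partial DIBAL reduction stops at the aldehyde because the aluminium hemiacetal is stable at −78 °C, and the cold, non-basic work-up preserves the α-stereocentre.

**Step 3**
Reactants: 4; 5 2-(triphenylphosphoranylidene)propanal
Product: 6 (2E,4S)-5-[(tert-butyldimethylsilyl)oxy]-2,4-dimethylpent-2-enal
Conditions: 5 (1.3 equiv), PhMe, 85 °C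
Reagents that add atoms: 2-(triphenylphosphoranylidene)propanal, CC(C=O)=P(c1ccccc1)(c1ccccc1)c1ccccc1
Why: Wittig olefination with a stabilised formyl ylide gives the E-trisubstituted enal under neutral conditions that do not epimerise the α-methyl aldehyde (the descriptor changes R→S only through CIP priorities).

**Step 4**
Reactants: 6; 5
Product: 7 (2E,4E,6S)-7-[(tert-butyldimethylsilyl)oxy]-2,4,6-trimethylhepta-2,4-dienal
Conditions: 5 (1.3 equiv), PhMe, 105 °C
Reagents that add atoms: 2-(triphenylphosphoranylidene)propanal, CC(C=O)=P(c1ccccc1)(c1ccccc1)c1ccccc1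
Why: Second stabilised-ylide Wittig homologation, E-selective; the more conjugated dienal product is less electrophilic than the enal, so mono-homologation dominates.

**Step 5**
Reactants: 7; 5
Product: 8 (2E,4E,6E,8S)-9-[(tert-butyldimethylsilyl)oxy]-2,4,6,8-tetramethylnona-2,4,6-trienal
Conditions: 5 (1.3 equiv), PhMe, 110 °C
Reagents that add atoms: 2-(triphenylphosphoranylidene)propanal, CC(C=O)=P(c1ccccc1)(c1ccccc1)c1ccccc1
Why: Third iteration of the same E-selective Wittig homologation completes the three CH=C(Me) units with no redox adjustments.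

**Step 6**
Reactants: 8; 9 diethyl benzylphosphonate
Product: 10 tert-butyldimethyl{[(2S,3E,5E,7E,9E)-2,4,6,8-tetramethyl-10-phenyldeca-3,5,7,9-tetraen-1-yl]oxy}silane
Conditions: 9 (1.3 equiv), NaHMDS (1.25 equiv), THF, −78 °C; add 8; → 0 °C
Reagents that add atoms: diethyl benzylphosphonate, CCOP(=O)(Cc1ccccc1)OCC
Why: Horner–Wadsworth–Emmons olefination with a benzylphosphonate anion gives the E-styrene; pre-forming the anion with slightly less base than phosphonate avoids free amide that could deprotonate the remote allylic C–H.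

**Step 7**
Reactants: 10
Product: 11 (2S,3E,5E,7E,9E)-2,4,6,8-tetramethyl-10-phenyldeca-3,5,7,9-tetraen-1-ol
Conditions: TBAF, THF, 0 °C → rt
Reagents that add atoms: none
Why: Fluoride-mediated desilylation; the tetraene and the allylic stereocentre are inert to TBAF.

**Step 8**
Reactants: 11
Product: 12 (2S,3E,5E,7E,9E)-2,4,6,8-tetramethyl-10-phenyldeca-3,5,7,9-tetraenal
Conditions: Dess–Martin periodinane, NaHCO3, CH2Cl2, 0 °C; quick filtration, used immediately
Reagents that add atoms: none
Why: Buffered Dess–Martin oxidation is near-neutral, so the epimerisable α-methyl-β,γ-unsaturated aldehyde is formed without racemisation or migration of the double bond into conjugation.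

**Step 9**
Reactants: 12; 13 propyltriphenylphosphonium bromide; 14 iodine
Product: 15 [(1E,3E,5E,7E,9S,10Z)-11-iodo-3,5,7,9-tetramethyltrideca-1,3,5,7,10-pentaen-1-yl]benzene
Conditions: 13, n-BuLi, THF; I2 (limiting), −78 °C; NaHMDS, −20 °C; then 12, −78 → −20 °C
Reagents that add atoms: propyltriphenylphosphonium bromide, CCC[P+](c1ccccc1)(c1ccccc1)c1ccccc1.[Br-]; iodine, II
Why: Zhao (Stork–Zhao-type) α-iodoalkylidene Wittig olefination is kinetically Z-selective, placing iodine cis to the aldehyde-derived carbon, and addition at −78 °C outruns enolisation of the sensitive aldehyde.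

**Step 10**
Reactants: 15; 16 prop-2-yn-1-ol (propargyl alcohol); 17 trimethylaluminium
Product: 18 (2E,4Z,6S,7E,9E,11E,13E)-4-ethyl-2,6,8,10,12-pentamethyl-14-phenyltetradeca-2,4,7,9,11,13-hexaen-1-ol
Conditions: 16, Me3Al (3 equiv), Cp2ZrCl2 (0.25 equiv), CH2Cl2, 0 °C → rt; evaporate volatiles; then 15, ZnCl2, Pd(PPh3)4 (5 mol %), THF, rt → 40 °C (alane 2.5 equiv relative to 15)
Reagents that add atoms: prop-2-yn-1-ol, C#CCO; trimethylaluminium, C[Al](C)C
Why: Negishi Zr-catalysed syn-methylalumination of propargyl alcohol gives the (E)-Al–CH=C(Me)CH2O– alane regioselectively, and Pd/Zn-catalysed cross-coupling with retention at both partners delivers the (2E,4Z)-dienol.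

**Step 11**
Reactants: 18
Product: 19 (2E,4Z,6S,7E,9E,11E,13E)-4-ethyl-2,6,8,10,12-pentamethyl-14-phenyltetradeca-2,4,7,9,11,13-hexaenal
Conditions: activated MnO2 (20 equiv), CH2Cl2, 0 °C → rt; filter through Celite, concentrate cold; crude 19 carried on at once
Reagents that add atoms: none
Why: Chemoselective MnO2 oxidation of the primary dienylic alcohol to the enal under neutral conditions, leaving the polyene and the doubly allylic C6 stereocentre untouched.

**Step 12**
Reactants: 19
Product: 20 (3R,3aS,6S,7R,7aR)-1-ethyl-3,4,6,7-tetramethyl-6-[(1E,3E)-2-methyl-4-phenylbuta-1,3-dien-1-yl]-3a,6,7,7a-tetrahydro-3H-indene-7-carbaldehyde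
Conditions: PhMe (0.01 M), BHT, rt → 60 °C, monitored by 1H NMR; chromatography
Reagents that add atoms: none
Why: Type-1 intramolecular Diels–Alder reaction of the C2=C3 enal dienophile with the C7=C8–C9=C10 diene, forming linear C3–C7 and C2–C10 (ring bonds C7a–C3a and C7–C6).
- Geometry-fixed relationships: the E-dienophile puts CHO cis to H7a, and the E,E-diene puts the C6 methyl cis to H3a.
- Endo/exo: the CHO-endo transition state gives the trans ring fusion and cis C6-Me/C7-Me.
- Facial selectivity: the C6–H of the linear precursor eclipses the diene to avoid A1,3 strain with the C8 methyl, so the dienophile adds anti to the C6 methyl, giving H3a cis to the C3 methyl.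

**Step 13**
Reactants: 20; 21 sodium chlorite
Product: 22 zyggomphic acid B, (3R,3aS,6S,7R,7aR)-1-ethyl-3,4,6,7-tetramethyl-6-[(1E,3E)-2-methyl-4-phenylbuta-1,3-dien-1-yl]-3a,6,7,7a-tetrahydro-3H-indene-7-carboxylic acid
Conditions: NaClO2, NaH2PO4, 2-methyl-2-butene (large excess), t-BuOH/THF/H2O, 0 °C → rt
Reagents that add atoms: sodium chlorite, [Na+].[O-]Cl=O
Why: Pinnick oxidation converts the hindered aldehyde (no α-hydrogen, so no epimerisation) to the acid chemoselectively, with 2-methyl-2-butene scavenging HOCl to protect the dienes.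

**Compound list**
1 | methyl (R)-3-hydroxy-2-methylpropanoate, (R)-Roche ester | OC[C@@H](C)C(=O)OC | starting material
2 | tert-butyldimethylsilyl chloride | CC(C)(C)[Si](C)(C)Cl | starting material (reagent)
3 | methyl (R)-3-[(tert-butyldimethylsilyl)oxy]-2-methylpropanoate | CC(C)(C)[Si](C)(C)OC[C@@H](C)C(=O)OC | intermediate
4 | (R)-3-[(tert-butyldimethylsilyl)oxy]-2-methylpropanal | CC(C)(C)[Si](C)(C)OC[C@@H](C)C=O | intermediate
5 | 2-(triphenylphosphoranylidene)propanal | CC(C=O)=P(c1ccccc1)(c1ccccc1)c1ccccc1 | starting material (reagent)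
6 | (2E,4S)-5-[(tert-butyldimethylsilyl)oxy]-2,4-dimethylpent-2-enal | CC(C)(C)[Si](C)(C)OC[C@@H](C)/C=C(\C)C=O | intermediate
7 | (2E,4E,6S)-7-[(tert-butyldimethylsilyl)oxy]-2,4,6-trimethylhepta-2,4-dienal | CC(C)(C)[Si](C)(C)OC[C@@H](C)/C=C(C)/C=C(\C)C=O | intermediate
8 | (2E,4E,6E,8S)-9-[(tert-butyldimethylsilyl)oxy]-2,4,6,8-tetramethylnona-2,4,6-trienal | CC(C)(C)[Si](C)(C)OC[C@@H](C)/C=C(C)/C=C(C)/C=C(\C)C=O | intermediate
9 | diethyl benzylphosphonate | CCOP(=O)(Cc1ccccc1)OCC | starting material (reagent)
10 | tert-butyldimethyl{[(2S,3E,5E,7E,9E)-2,4,6,8-tetramethyl-10-phenyldeca-3,5,7,9-tetraen-1-yl]oxy}silane | CC(C)(C)[Si](C)(C)OC[C@@H](C)/C=C(C)/C=C(C)/C=C(C)/C=C/c1ccccc1 | intermediate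
11 | (2S,3E,5E,7E,9E)-2,4,6,8-tetramethyl-10-phenyldeca-3,5,7,9-tetraen-1-ol | OC[C@@H](C)/C=C(C)/C=C(C)/C=C(C)/C=C/c1ccccc1 | intermediate
12 | (2S,3E,5E,7E,9E)-2,4,6,8-tetramethyl-10-phenyldeca-3,5,7,9-tetraenal | O=C[C@@H](C)/C=C(C)/C=C(C)/C=C(C)/C=C/c1ccccc1 | intermediate
13 | propyltriphenylphosphonium bromide | CCC[P+](c1ccccc1)(c1ccccc1)c1ccccc1.[Br-] | starting material (reagent)
14 | iodine | II | starting material (reagent)
15 | [(1E,3E,5E,7E,9S,10Z)-11-iodo-3,5,7,9-tetramethyltrideca-1,3,5,7,10-pentaen-1-yl]benzene | CC/C(I)=C/[C@@H](C)/C=C(C)/C=C(C)/C=C(C)/C=C/c1ccccc1 | intermediate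
16 | prop-2-yn-1-ol | C#CCO | starting material
17 | trimethylaluminium | C[Al](C)C | starting material (reagent)
18 | (2E,4Z,6S,7E,9E,11E,13E)-4-ethyl-2,6,8,10,12-pentamethyl-14-phenyltetradeca-2,4,7,9,11,13-hexaen-1-ol | OC/C(C)=C/C(CC)=C\[C@@H](C)/C=C(C)/C=C(C)/C=C(C)/C=C/c1ccccc1 | intermediate
19 | (2E,4Z,6S,7E,9E,11E,13E)-4-ethyl-2,6,8,10,12-pentamethyl-14-phenyltetradeca-2,4,7,9,11,13-hexaenal | O=C/C(C)=C/C(CC)=C\[C@@H](C)/C=C(C)/C=C(C)/C=C(C)/C=C/c1ccccc1 | intermediate
20 | (3R,3aS,6S,7R,7aR)-1-ethyl-3,4,6,7-tetramethyl-6-[(1E,3E)-2-methyl-4-phenylbuta-1,3-dien-1-yl]-3a,6,7,7a-tetrahydro-3H-indene-7-carbaldehyde | CCC1=C[C@@H](C)[C@@H]2C(C)=C[C@](C)(/C=C(C)/C=C/c3ccccc3)[C@](C)(C=O)[C@@H]12 | intermediate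
21 | sodium chlorite | [Na+].[O-]Cl=O | starting material (reagent)
22 | zyggomphic acid B | CCC1=C[C@@H](C)[C@@H]2C(C)=C[C@](C)(/C=C(C)/C=C/c3ccccc3)[C@](C)(C(=O)O)[C@@H]12 | target

**Total steps:** 13. **Longest linear sequence:** 13 (fully linear from the (R)-Roche ester).

**Steps most likely to fail, with fallbacks**
1. Step 9 (with step 8): aldehyde 12 can epimerise or conjugate, and the iodo-olefination may give modest yield and Z/E ratio. Fallback: Still–Gennari olefination of 12 with methyl 2-[bis(2,2,2-trifluoroethoxy)phosphoryl]butanoate (KHMDS, 18-crown-6, −78 °C) to the (Z)-2-ethyl enoate, then DIBAL, MnO2, and Wittig with Ph3P=C(Me)CO2Me. The resulting (2E,4Z)-dienoate cyclises and the ester is saponified, replacing the iodide/cross-coupling logic entirely.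
2. Step 12: the thermal cycloaddition could give an endo/exo or facial mixture, be slowed by the inward methyl on the diene terminus, or lose out to a [1,5]-H shift across the Z-diene. Fallback: switch from substrate control to auxiliary and Lewis-acid control. Couple 15 with an (E)-3-stannyl-2-methylacryloyl Evans oxazolidinone (Stille), run a Me2AlCl-promoted Diels–Alder at low temperature, then cleave with LiOOH to give the acid directly.
3. Step 5 (and step 4): the iterative formyl-ylide Wittig on conjugated aldehydes may over-homologate, stall, or erode E/Z purity. Fallback: convergent Negishi assembly. Convert 4 by Corey–Fuchs/MeI to the methyl alkyne and then by Cp2Zr(H)Cl/I2 to the (E)-vinyl iodide TBSOCH2CH(Me)CH=C(Me)I. Cross-couple it (Pd/ZnCl2) with the alkenylalane from Zr-catalysed methylalumination of (3E,5E)-4-methyl-6-phenylhexa-3,5-dien-1-yne (built from (E)-β-bromostyrene by alkynylation/carboalumination) to reach 10 without polyenal intermediates.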